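**Strategy.** The plan cuts the C1–C2 and C5–C10 bonds (labdane numbering) of ring A in one retro-[4+2] move. The key step is a thermal intramolecular Diels–Alder reaction of an open-chain triene that closes ring A (C1, C2, C3, C4, C5, C10) and ring B (C5 to C10) at once and sets C5 and the quaternary C10. It exploits the C9 stereocentre with its C10(CH3)=C1 isopropenyl group, which is C4 of (S)-limonene; the cleaved limonene ring gives C7, C8, C11, C12, C13 and C16. The diene, C2=C3–C4(CO2Me)=C5, is a (Z)-2-vinyl enoate whose ester becomes C19; C7 and C9 steer the facial course.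

Key step: step 10

Remark: labdane numbering (C1–C20) is used for the target and for the atoms that become it; CIP descriptors in open-chain names follow each compound's own chain numbering.

Assumption: the sense of induction in step 4 is taken from the behaviour of this catalyst class with aryl and alkenyl aldehydes, recalled as (R)-acid giving (R)-carbinol; the antipodal acid would be used if the sense proved opposite.

**Route**

Step 1
Reactants: 1 (S)-(−)-limonene
Product: 3 (5S)-7,7-dimethoxy-5-(prop-1-en-2-yl)heptan-2-one, via keto aldehyde 2 (not isolated)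
Conditions: O3 (1.0 equiv), CH2Cl2/MeOH, −78 °C; Me2S, −78 °C → rt; then TsOH·H2O (cat.), MeOH, rt
Reagents that add atoms: ozone [O-][O+]=O; methanol CO
Why: Ozonolysis: with one equivalent of ozone the electron-rich trisubstituted ring alkene should be cleaved faster than the 1,1-disubstituted isopropenyl group, and mild acid in methanol acetalises only the aldehyde, which frees the methyl ketone (C13) for olefination; the limonene stereocentre (future C9) is not touched.

Step 2
Reactants: 3 (5S)-7,7-dimethoxy-5-(prop-1-en-2-yl)heptan-2-one; 4 triethyl phosphonoacetate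
Product: 6 ethyl (2E,6S)-3-methyl-8-oxo-6-(prop-1-en-2-yl)oct-2-enoate, via acetal enoate 5 (not isolated)
Conditions: NaH, THF, 0 → 50 °C; then 1 M aq. HCl, THF, rt; chromatographic removal of the minor 2Z isomer
Reagents that add atoms: water O
Why: Horner–Wadsworth–Emmons olefination of the methyl ketone with a stabilised phosphonate anion should favour the E-trisubstituted enoate (C13=C14), and the aqueous acid of the work-up hydrolyses the dimethyl acetal (the aldehyde oxygen comes from water) without touching the enoate or the isopropenyl group.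

Step 3
Reactants: 6 ethyl (2E,6S)-3-methyl-8-oxo-6-(prop-1-en-2-yl)oct-2-enoate
Product: 7 ethyl (2E,6R)-7-formyl-3-methyl-6-(prop-1-en-2-yl)octa-2,7-dienoate
Conditions: 37% aq. CH2O, pyrrolidine (10 mol %), propionic acid (10 mol %), i-PrOH, 45 °C
Reagents that add atoms: formaldehyde C=O
Why: Amine-catalysed α-methylenation (Mannich condensation of the enamine with formaldehyde, then elimination) installs C17 on C8; no ketone is left for an intramolecular aldol reaction, the allylic stereocentre is not enolisable, and its descriptor changes from S to R only because the CIP priorities change.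

Step 4
Reactants: 7 ethyl (2E,6R)-7-formyl-3-methyl-6-(prop-1-en-2-yl)octa-2,7-dienoate; 8 allenylboronic acid pinacol ester
Product: 10 ethyl (2E,6R,8S)-8-hydroxy-3-methyl-7-methylidene-6-(prop-1-en-2-yl)undec-2-en-10-ynoate, via pinacol borate 9 (not isolated)
Conditions: (S)-3,3'-bis(2,4,6-triisopropylphenyl)-1,1'-binaphthyl-2,2'-diyl hydrogen phosphate (10 mol %), 4 Å molecular sieves, toluene, −30 °C; aqueous work-up
Reagents that add atoms: none
Why: Chiral phosphoric acid-catalysed propargylation of the aldehyde by the allenylboronate through a closed six-membered SE2' transition state gives only the 1,2-adduct with a terminal alkyne and sets C7 under catalyst control (Si-face attack expected for the (S)-acid); the minor C7 epimer is a diastereomer and is removed by chromatography.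

Step 5
Reactants: 10 ethyl (2E,6R,8S)-8-hydroxy-3-methyl-7-methylidene-6-(prop-1-en-2-yl)undec-2-en-10-ynoate
Product: 11 (2E,6R,8S)-3-methyl-7-methylidene-6-(prop-1-en-2-yl)undec-2-en-10-yne-1,8-diol
Conditions: i-Bu2AlH (3.5 equiv), CH2Cl2, −78 → 0 °C; Rochelle salt work-up
Reagents that add atoms: none
Why: DIBAL-H reduces the conjugated ethyl ester to the E-allylic alcohol (C15) by 1,2-hydride delivery and leaves the alkyne and the alkenes alone.

Step 6
Reactants: 11 (2E,6R,8S)-3-methyl-7-methylidene-6-(prop-1-en-2-yl)undec-2-en-10-yne-1,8-diol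
Product: 12 (2E,6R,8S)-1,8-bis(tert-butyldimethylsilyloxy)-3-methyl-7-methylidene-6-(prop-1-en-2-yl)undec-2-en-10-yne
Conditions: TBSCl (2.5 equiv), imidazole, DMF, rt
Reagents that add atoms: tert-butyldimethylsilyl chloride CC(C)(C)[Si](C)(C)Cl
Why: Standard silylation protects both hydroxyls in one operation; the C7 ether must stay until after step 11, because a free C7 hydroxyl would lactonise onto the cis ester of the later dienoate.

Step 7
Reactants: 12 (2E,6R,8S)-1,8-bis(tert-butyldimethylsilyloxy)-3-methyl-7-methylidene-6-(prop-1-en-2-yl)undec-2-en-10-yne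
Product: 14 methyl (5S,7R,10E)-5,12-bis(tert-butyldimethylsilyloxy)-10-methyl-6-methylidene-7-(prop-1-en-2-yl)dodec-10-en-2-ynoate, via lithium acetylide 13 (not isolated)
Conditions: n-BuLi, THF, −78 °C; ClCO2Me, −78 → 0 °C
Reagents that add atoms: methyl chloroformate COC(=O)Cl; n-butyllithium [Li]CCCC (lithium of intermediate 13 only)
Why: Deprotonation of the terminal alkyne and C-acylation of the lithium acetylide with the chloroformate gives the 2-ynoate, which places the future C19 carbon on C4.

Step 8
Reactants: 14 methyl (5S,7R,10E)-5,12-bis(tert-butyldimethylsilyloxy)-10-methyl-6-methylidene-7-(prop-1-en-2-yl)dodec-10-en-2-ynoate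
Product: 15 methyl (2E,5S,7R,10E)-5,12-bis(tert-butyldimethylsilyloxy)-10-methyl-6-methylidene-7-(prop-1-en-2-yl)-2-(tributylstannyl)dodeca-2,10-dienoate
Conditions: Bu3SnH (1.2 equiv), Pd(PPh3)4 (3 mol %), THF, 0 °C → rt
Reagents that add atoms: tributyltin hydride CCCC[SnH](CCCC)CCCC
Why: Palladium-catalysed hydrostannation of a 2-ynoate is a syn addition that puts tin on the α-carbon (C4) and hydrogen on C5, so C6 ends up cis to the ester and trans to the tin.

Step 9
Reactants: 15 methyl (2E,5S,7R,10E)-5,12-bis(tert-butyldimethylsilyloxy)-10-methyl-6-methylidene-7-(prop-1-en-2-yl)-2-(tributylstannyl)dodeca-2,10-dienoate; 16 vinyl bromide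
Product: 17 methyl (2Z,5S,7R,10E)-5,12-bis(tert-butyldimethylsilyloxy)-2-ethenyl-10-methyl-6-methylidene-7-(prop-1-en-2-yl)dodeca-2,10-dienoate
Conditions: Pd2(dba)3 (2.5 mol %), AsPh3 (20 mol %), CuI (20 mol %), NMP, 45 °C, sealed vessel
Reagents that add atoms: none
Why: Stille coupling replaces tin by vinyl with retention of the alkene geometry (CuI speeds up transmetalation of the hindered α-stannyl enoate), which gives the diene with C6 on the outside, as the cycloaddition needs.

Step 10
Reactants: 17 methyl (2Z,5S,7R,10E)-5,12-bis(tert-butyldimethylsilyloxy)-2-ethenyl-10-methyl-6-methylidene-7-(prop-1-en-2-yl)dodeca-2,10-dienoate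
Product: 18 methyl 7β,15-bis(tert-butyldimethylsilyloxy)-18-norlabda-3,8(17),13E-trien-19-oate (5α-H, 9α-H, 10β-CH3, trans-fused)
Conditions: toluene (0.005 M), BHT (0.2 equiv), 200 °C, sealed tube
Reagents that add atoms: none
Why: Concerted, asynchronous thermal [4+2] cycloaddition (type 1 intramolecular Diels–Alder) of the electron-poor (Z)-2-vinyl enoate diene C2=C3–C4(CO2Me)=C5 with the isopropenyl group C10=C1, which forms C1–C2 and C5–C10 together and leaves the new C3=C4 bond conjugated with the ester. The closest known reaction type is the thermal cyclisation of 1,3,9-decatrienes carrying an unactivated 1,1-disubstituted dienophile, which gives angular-methyl octalins. Ring A (C1, C2, C3, C4, C5, C10) closes as the cyclohexene of the cycloaddition itself, and ring B (C5 to C10) closes as the fused ring through the C5–C10 bond, the four-atom tether C6–C7–C8–C9 allowing only the fused, not the bridged, mode. The trans ring fusion at C5 and C10 (5α-H, 10β-CH3) should come from the chair-like folding with C9 exo and the methyl under the diene, because the C4 ester on the diene carbon next to the tether clashes with C6 and C7 in the cis-fused folding. The absolute sense is set by C9 and C7, which are 1,3-cis on the nascent ring B, so that only one chair holds the side chain and the silyloxy group equatorial; this puts C10–CH3 anti to C9–H. The step needs site selectivity (only C10=C1 can reach the diene in a strain-free fused transition state; C8=C17 and C13=C14 cannot), an outside position of C6 on the diene (secured by steps 8 and 9) and suppression of diene dimerisation (high dilution, radical inhibitor).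

Step 11
Reactants: 18 methyl 7β,15-bis(tert-butyldimethylsilyloxy)-18-norlabda-3,8(17),13E-trien-19-oate
Product: 20 methyl 7β,15-bis(tert-butyldimethylsilyloxy)labda-8(17),13E-dien-19-oate, via lithium enolate 19 (not isolated)
Conditions: Li(s-Bu)3BH (1.2 equiv), THF, −78 °C; then MeI (5 equiv), HMPA, −78 → 0 °C
Reagents that add atoms: iodomethane CI; lithium tri-sec-butylborohydride [Li+].CCC(C)[BH-](C(C)CC)C(C)CC (lithium of intermediate 19 only)
Why: Conjugate reduction–alkylation: hydride adds to C3 of the enoate and the resulting ester enolate is methylated at C4 from the α-face, anti to the axial C10 methyl that blocks the β-face, so the new methyl (C18) is equatorial and the ester (C19) axial.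

Step 12
Reactants: 20 methyl 7β,15-bis(tert-butyldimethylsilyloxy)labda-8(17),13E-dien-19-oate
Product: 21 methyl 7β,15-dihydroxylabda-8(17),13E-dien-19-oate
Conditions: Bu4NF (3 equiv), THF, rt
Reagents that add atoms: none
Why: Fluoride cleaves both silyl ethers; the hindered methyl ester and the alkenes are inert, and the equatorial C7 hydroxyl cannot reach the axial C19 ester, so no lactone forms.

Step 13
Reactants: 21 methyl 7β,15-dihydroxylabda-8(17),13E-dien-19-oate
Product: 22 methyl 7β,15-diacetoxylabda-8(17),13E-dien-19-oate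
Conditions: Ac2O, pyridine, DMAP (cat.), CH2Cl2, rt
Reagents that add atoms: acetic anhydride CC(=O)OC(C)=O
Why: DMAP-catalysed acylation esterifies both the primary C15 and the equatorial secondary C7 hydroxyl.

Step 14
Reactants: 22 methyl 7β,15-diacetoxylabda-8(17),13E-dien-19-oate
Product: 23 methyl 7β-acetoxy-15-hydroxylabda-8(17),13E-dien-19-oate (CNP0329157.1)
Conditions: Candida antarctica lipase B (immobilised), n-BuOH (5 equiv), t-BuOMe, 30 °C
Reagents that add atoms: none
Why: Lipase-catalysed alcoholysis (serine hydrolase, acyl-enzyme mechanism) should remove only the unhindered primary allylic acetate at C15, because the secondary C7 acetate next to the exocyclic methylene on the decalin and the neopentyl C19 methyl ester do not fit the active site.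

**Compound list**

1 | (S)-(−)-limonene, (4S)-1-methyl-4-(prop-1-en-2-yl)cyclohex-1-ene | CC1=CC[C@H](CC1)C(C)=C | starting material
2 | (3S)-6-oxo-3-(prop-1-en-2-yl)heptanal (not isolated) | CC(=C)[C@H](CC=O)CCC(C)=O | intermediate
3 | (5S)-7,7-dimethoxy-5-(prop-1-en-2-yl)heptan-2-one | CC(=C)[C@H](CC(OC)OC)CCC(C)=O | intermediate
4 | triethyl phosphonoacetate | CCOC(=O)CP(=O)(OCC)OCC | starting material
5 | ethyl (2E,6S)-8,8-dimethoxy-3-methyl-6-(prop-1-en-2-yl)oct-2-enoate (not isolated) | CC(=C)[C@H](CC(OC)OC)CC/C(C)=C/C(=O)OCC | intermediate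
6 | ethyl (2E,6S)-3-methyl-8-oxo-6-(prop-1-en-2-yl)oct-2-enoate | CC(=C)[C@H](CC=O)CC/C(C)=C/C(=O)OCC | intermediate
7 | ethyl (2E,6R)-7-formyl-3-methyl-6-(prop-1-en-2-yl)octa-2,7-dienoate | C=C(C=O)[C@@H](C(C)=C)CC/C(C)=C/C(=O)OCC | intermediate
8 | allenylboronic acid pinacol ester, 4,4,5,5-tetramethyl-2-(propa-1,2-dienyl)-1,3,2-dioxaborolane | C=C=CB1OC(C)(C)C(C)(C)O1 | starting material
9 | O-pinacolboryl derivative of 10 (not isolated) | C=C([C@@H](OB1OC(C)(C)C(C)(C)O1)CC#C)[C@@H](C(C)=C)CC/C(C)=C/C(=O)OCC | intermediate
10 | ethyl (2E,6R,8S)-8-hydroxy-3-methyl-7-methylidene-6-(prop-1-en-2-yl)undec-2-en-10-ynoate | C=C([C@@H](O)CC#C)[C@@H](C(C)=C)CC/C(C)=C/C(=O)OCC | intermediate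
11 | (2E,6R,8S)-3-methyl-7-methylidene-6-(prop-1-en-2-yl)undec-2-en-10-yne-1,8-diol | C=C([C@@H](O)CC#C)[C@@H](C(C)=C)CC/C(C)=C/CO | intermediate
12 | (2E,6R,8S)-1,8-bis(tert-butyldimethylsilyloxy)-3-methyl-7-methylidene-6-(prop-1-en-2-yl)undec-2-en-10-yne | C=C([C@@H](O[Si](C)(C)C(C)(C)C)CC#C)[C@@H](C(C)=C)CC/C(C)=C/CO[Si](C)(C)C(C)(C)C | intermediate
13 | lithium acetylide of 12 (not isolated) | C=C([C@@H](O[Si](C)(C)C(C)(C)C)CC#C[Li])[C@@H](C(C)=C)CC/C(C)=C/CO[Si](C)(C)C(C)(C)C | intermediate
14 | methyl (5S,7R,10E)-5,12-bis(tert-butyldimethylsilyloxy)-10-methyl-6-methylidene-7-(prop-1-en-2-yl)dodec-10-en-2-ynoate | C=C([C@@H](O[Si](C)(C)C(C)(C)C)CC#CC(=O)OC)[C@@H](C(C)=C)CC/C(C)=C/CO[Si](C)(C)C(C)(C)C | intermediate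
15 | methyl (2E,5S,7R,10E)-5,12-bis(tert-butyldimethylsilyloxy)-10-methyl-6-methylidene-7-(prop-1-en-2-yl)-2-(tributylstannyl)dodeca-2,10-dienoate | C=C([C@@H](O[Si](C)(C)C(C)(C)C)C/C=C(/[Sn](CCCC)(CCCC)CCCC)C(=O)OC)[C@@H](C(C)=C)CC/C(C)=C/CO[Si](C)(C)C(C)(C)C | intermediate
16 | vinyl bromide | C=CBr | starting material
17 | methyl (2Z,5S,7R,10E)-5,12-bis(tert-butyldimethylsilyloxy)-2-ethenyl-10-methyl-6-methylidene-7-(prop-1-en-2-yl)dodeca-2,10-dienoate | C=C([C@@H](O[Si](C)(C)C(C)(C)C)C/C=C(/C=C)C(=O)OC)[C@@H](C(C)=C)CC/C(C)=C/CO[Si](C)(C)C(C)(C)C | intermediate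
18 | methyl 7β,15-bis(tert-butyldimethylsilyloxy)-18-norlabda-3,8(17),13E-trien-19-oate | C=C1[C@@H](O[Si](C)(C)C(C)(C)C)C[C@@H]2[C@](C)(CCC=C2C(=O)OC)[C@H]1CC/C(C)=C/CO[Si](C)(C)C(C)(C)C | intermediate
19 | lithium enolate of the C4 ester after hydride addition to C3 of 18 (not isolated; enolate geometry left open) | C=C1[C@@H](O[Si](C)(C)C(C)(C)C)C[C@@H]2[C@](C)(CCCC2=C(OC)O[Li])[C@H]1CC/C(C)=C/CO[Si](C)(C)C(C)(C)C | intermediate
20 | methyl 7β,15-bis(tert-butyldimethylsilyloxy)labda-8(17),13E-dien-19-oate | C=C1[C@@H](O[Si](C)(C)C(C)(C)C)C[C@@H]2[C@](C)(CCC[C@]2(C)C(=O)OC)[C@H]1CC/C(C)=C/CO[Si](C)(C)C(C)(C)C | intermediate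
21 | methyl 7β,15-dihydroxylabda-8(17),13E-dien-19-oate | C=C1[C@@H](O)C[C@@H]2[C@](C)(CCC[C@]2(C)C(=O)OC)[C@H]1CC/C(C)=C/CO | intermediate
22 | methyl 7β,15-diacetoxylabda-8(17),13E-dien-19-oate | C=C1[C@@H](OC(C)=O)C[C@@H]2[C@](C)(CCC[C@]2(C)C(=O)OC)[C@H]1CC/C(C)=C/COC(C)=O | intermediate
23 | methyl 7β-acetoxy-15-hydroxylabda-8(17),13E-dien-19-oate (CNP0329157.1) | C=C1[C@@H](OC(C)=O)C[C@@H]2[C@](C)(CCC[C@]2(C)C(=O)OC)[C@H]1CC/C(C)=C/CO | target

**Count**

Total steps: 14. Longest linear sequence: 14 steps, from 1 to 23.

**Steps most likely to fail**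

Step 10 (key step). The thermal cycloaddition may be too slow relative to thermal decomposition of the triene, or the folding of the tether may give part of the cis-fused adduct. The fallback sets out from 17 and comes back at 18. A cationic rhodium catalyst ([Rh(cod)Cl]2/AgSbF6, CH2Cl2, 25–40 °C) would effect the formal [4+2] cycloaddition of the unactivated diene and alkene by oxidative cyclisation to a rhodacycle and reductive elimination. This is a metal-templated stepwise mechanism instead of the pericyclic one, and it runs at a temperature where the thermal side reactions are absent. The ring-fusion outcome under rhodium is not predicted here and would have to be checked. It makes no new compound (F0).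

Step 11. Hydride delivery may go 1,2 instead of 1,4, or the hindered boron-complexed enolate may alkylate sluggishly or on oxygen. The fallback sets out from 18 and comes back at 20 and separates the two events. Single-electron conjugate reduction with Mg in MeOH (0 °C → rt) should give the saturated ester methyl 7β,15-bis(tert-butyldimethylsilyloxy)-18-norlabda-8(17),13E-dien-19-oate F1 as a mixture of C4 epimers, which is of no consequence. Deprotonation with LiN(i-Pr)2 (THF, −78 °C) and methylation with MeI/HMPA then gives 20, with the same α-face preference imposed by the axial C10 methyl.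

Step 9. Transmetalation of the hindered α-stannyl enoate may be slow, which leads to protodestannylation or homocoupling, and the volatile vinyl halide may be lost. The fallback sets out from 15 and comes back at 17 and reverses the polarity of the coupling partners. Iododestannylation (I2, CH2Cl2, 0 °C, retention of geometry) should give the α-iodo enoate methyl (2E,5S,7R,10E)-5,12-bis(tert-butyldimethylsilyloxy)-2-iodo-10-methyl-6-methylidene-7-(prop-1-en-2-yl)dodeca-2,10-dienoate F2. Suzuki–Miyaura coupling with potassium vinyltrifluoroborate (PdCl2(dppf), Cs2CO3, THF/H2O, 60 °C) then gives 17.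

**Further compounds**

F0 | step 10 | none | none
F1 | step 11 | methyl 7β,15-bis(tert-butyldimethylsilyloxy)-18-norlabda-8(17),13E-dien-19-oate (mixture of C4 epimers) | C=C1[C@@H](O[Si](C)(C)C(C)(C)C)C[C@@H]2[C@](C)(CCCC2C(=O)OC)[C@H]1CC/C(C)=C/CO[Si](C)(C)C(C)(C)C
F2 | step 9 | methyl (2E,5S,7R,10E)-5,12-bis(tert-butyldimethylsilyloxy)-2-iodo-10-methyl-6-methylidene-7-(prop-1-en-2-yl)dodeca-2,10-dienoate | C=C([C@@H](O[Si](C)(C)C(C)(C)C)C/C=C(/I)C(=O)OC)[C@@H](C(C)=C)CC/C(C)=C/CO[Si](C)(C)C(C)(C)C
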